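Whatever happened in this closed flask, the fractions of the charge held as J, Z, E, X and G had to add up to one, and I started from that sum.

J 0.20 M; time 80 min

    J ⇌ Z (K1 = 3.1, k1 = 0.38 s⁻¹)
    J ⇌ E (K2 = 2.9, k2 = 0.22 s⁻¹)
    Z ⇌ E (k3 = 0.040 s⁻¹)
    Z ⇌ X (K4 = 11, k4 = 0.16 s⁻¹)
    J ⇌ G (K5 = 0.62, k5 = 0.045 s⁻¹)

- which holds at 80 min: what has brought the reaction to rest, or that it has not come to rest (forward and back rates have come level / it is still moving / all of J has reacted)
- share of the J used up at 80 min
- Z at 80 min, in percent of the J charged
- X at 80 min, in percent of the J charged
- amount of Z if the flask were left three thousand times as long, in percent of the J charged

- what has gone from J into another species counts as reacted, even if it can come back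
- the reaction counts as stopped when no species that holds the J changes by six tenths of a point or more over the second half of the time
- run time (flask): 80 min

I first turned the constants into times. Of the steps taken each by itself, the exchange of Z and E had the longest relaxation half-life, 0.140 min, and the run lasted far longer, 80 min. So I expected thermodynamic control at the asked time, and I gave each species a weight: its balance amount with J counted as one.

I then built the flask up one process at a time. With the step from J to Z by itself, Z had the weight 3.1, which put 0.756 of the charge in Z. Adding the step from J to E, with weight 2.9, brought Z down to 0.443, and adding G, with weight 0.62, brought it to 0.407. The path from Z to E brought no new weight, as its constant is the ratio of the two weights already there, and it left the conversion of J as it was. X came last, reached through Z with the weight 34.1, and this raised the sum of the weights to 41.7. The number I carried forward was the balance share of Z, the weight of Z divided by the sum of the weights: 0.0743 of the charge. Every step ran first order, and no charge stands in that sum. The same sum gave me 0.817 of the charge in X and 0.0240 left as J.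

The forecast worked from the same balance. It said that at the asked time forward and back rates have come level, with a conversion of 97.6%, Z at 7.43%, X at 81.7%, and Z at 7.43% after the far longer wait. In its own words: “The cycle is thermodynamically consistent, so a longer time changes nothing.”

The simulation gave the outcome that forward and back rates have come level, with 97.6% of the J used up, Z at 7.43%, X at 81.7%, and Z at 7.43% after the far longer wait. The largest change of any share over the second half of the time was 0 percentage points. The balance share of Z, 7.43%, holds no charge, so I put it to the neighbouring flask charged with 0.080 M of J in place of 0.20 M, and at 80.0 min that flask read Z at 7.43% of its own charge.

The numbers of this flask are invented; the rest is arithmetic.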